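Ring C of the flavonol holds one carbon, C3, wedged between C2 (bonded to O1 and ring B) and the C4 carbonyl. Excising it contracts the pyranone to a 2-arylbenzofuran-3-one, and the C2=C3 π bond of that ketone's enol form is where a carbene can put the carbon back. In one operation dibromocarbene adds to the silyl enol ether and the cyclopropane opens. This forges C2–C3 and C3–C4, enlarges furan to pyranone and leaves bromine on C3 as the handle for O3. The precursor is a 2-aryl-3-(tert-butyldimethylsiloxy)benzofuran with MOM on the future O5, O7 and O4' and benzyl on O3'. TBS, not TMS, is used because it outlasts tert-butoxide.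

Key step: step 5

Assumption: the target has no stereogenic centre, axis or double-bond isomerism, so nothing needs stereocontrol; the free bis(hydrogen sulfate) drawn is released from its ammonium salt only in the last operation, because aryl hydrogen sulfates hydrolyse under their own acidity.

Step 1
Reactants: 1 4,6-dihydroxybenzofuran-3(2H)-one
Product: 2 4,6-bis(methoxymethoxy)benzofuran-3(2H)-one
Conditions: MOMCl (2.6 equiv), iPr2NEt (3.5 equiv), CH2Cl2/DMF, 0 °C to rt
Reagents that add atoms: chloromethyl methyl ether (MOMCl), COCCl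
Why: Williamson-type O-alkylation (MOM acetal formation) should cap both phenols, since the amine base is too weak to enolise C2 appreciably and the C4 hydroxyl is only loosely chelated by the five-ring ketone.

Step 2
Reactants: 3 2-(benzyloxy)phenol
Product: 4 2-(benzyloxy)-4-bromophenol
Conditions: NBS (1.0 equiv), MeCN, −10 °C to rt, dark
Reagents that add atoms: N-bromosuccinimide, O=C1CCC(=O)N1Br
Why: Electrophilic aromatic bromination is steered para to the free hydroxyl, the stronger donor, which places bromine para to the future O4' and meta to the benzyloxy group.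

Step 3
Reactants: 4 2-(benzyloxy)-4-bromophenol
Product: 5 2-(benzyloxy)-4-bromo-1-(methoxymethoxy)benzene
Conditions: MOMCl (1.3 equiv), iPr2NEt (1.8 equiv), CH2Cl2, 0 °C to rt
Reagents that add atoms: chloromethyl methyl ether (MOMCl), COCCl
Why: Routine phenol O-alkylation (MOM protection) gives O4' the same acid-labile mask as O5 and O7, so that one later operation bares all three.

Step 4
Reactants: 2 4,6-bis(methoxymethoxy)benzofuran-3(2H)-one; 5 2-(benzyloxy)-4-bromo-1-(methoxymethoxy)benzene
Product: 7 {2-[3-(benzyloxy)-4-(methoxymethoxy)phenyl]-4,6-bis(methoxymethoxy)benzofuran-3-yloxy}(tert-butyl)dimethylsilane, via sodium enolate 6 (not isolated)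
Conditions: PdCl2(dtbpf) (2 mol %), NaOtBu (2.2 equiv), THF, 60 °C, argon; then TBSCl (1.5 equiv), 0 °C to rt; Et3N-deactivated silica
Reagents that add atoms: tert-butyldimethylsilyl chloride (TBSCl), CC(C)(C)[Si](C)(C)Cl; sodium tert-butoxide, CC(C)(C)[O-].[Na+] (only the sodium ion of 6)
Why: In this palladium-catalysed ketone α-arylation (Buchwald–Hartwig type) two equivalents of base hold all ketone as enolate so that self-aldol is shut off, the monoarylated product rests as the hindered, stabilised 3-oxidobenzofuran 6 so that a second arylation is disfavoured, and O-silylation in the same flask avoids handling the autoxidation-prone 2-aryl ketone.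

Step 5
Reactants: 7 {2-[3-(benzyloxy)-4-(methoxymethoxy)phenyl]-4,6-bis(methoxymethoxy)benzofuran-3-yloxy}(tert-butyl)dimethylsilane; 8 bromoform
Product: 11 2-[3-(benzyloxy)-4-(methoxymethoxy)phenyl]-3-bromo-5,7-bis(methoxymethoxy)-4H-chromen-4-one, via dibromocyclopropane 9 (not isolated), via siloxyflavylium bromide 10 (not isolated)
Conditions: CHBr3 (3 equiv), KOtBu (3 equiv, added in portions to 7 and CHBr3), toluene, −30 °C to rt, argon; then sat. aq NaHCO3
Reagents that add atoms: bromoform (8), BrC(Br)Br
Why: Proposed new method: electrophilic singlet dibromocarbene, made from CHBr3 and KOtBu, should add in a concerted [2+1] cheletropic step to the C2=C3 enol-ether bond of 7, the most electron-rich π bond present because O1, the siloxy oxygen and the 2-aryl group all feed it, giving the cis-fused dibromocyclopropane 9. Ionisation of the endo C–Br bond is coupled to a 2π disrotatory electrocyclic opening that breaks the shared former C2–C3 bond, so the six-membered ring is not closed by a cyclisation but arises by merging the three- and five-membered rings, and the cation formed is the aromatic 4-siloxyflavylium ion 10, which its bromide counter-ion desilylates to the 4-pyranone 11. The closest known reaction types are the dihalocarbene enlargement of cyclic silyl enol ethers to 2-halo-2-enones, the Ciamician–Dennstedt carbon insertion into pyrroles and indoles, and the thermal opening of benzofuran–dihalocarbene adducts to 3-halochromenes, none of which has been run on a 2-aryl-3-siloxybenzofuran to give a flavone. No stereocentre survives, since the two in 9 are cis by ring constraint, racemic and erased on opening. Two selectivities are needed: carbene capture by the enol ether rather than by the benzenoid rings or the OCH2 C–H bonds, secured by its far higher nucleophilicity and a limited carbene excess, and cleavage of the internal rather than an external cyclopropane bond, secured by the TBS group, which resists tert-butoxide so that no cyclopropanolate (which would open to a 2-dibromomethyl ketone) forms before ionisation. TBS also leaves as sluggish TBSBr, whereas a TMS group would release TMSBr, a reagent that strips MOM ethers.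

Step 6
Reactants: 11 2-[3-(benzyloxy)-4-(methoxymethoxy)phenyl]-3-bromo-5,7-bis(methoxymethoxy)-4H-chromen-4-one
Product: 12 3-(benzyloxy)-2-[3-(benzyloxy)-4-(methoxymethoxy)phenyl]-5,7-bis(methoxymethoxy)-4H-chromen-4-one
Conditions: BnOH (1.5 equiv), RockPhos Pd G3 (3 mol %), Cs2CO3 (1.5 equiv), dry toluene, 90 °C
Reagents that add atoms: benzyl alcohol, OCc1ccccc1
Why: In this palladium-catalysed C–O cross-coupling of a C(sp2)–Br bond with a primary alcohol (Buchwald-type etherification) 3-halochromones add oxidatively with ease, the bulky biaryl phosphine and the two flanking groups favour C–O reductive elimination over β-hydride elimination, and O3 arrives already benzylated, which is required because a free 3-OH would compete in the sulfation.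

Step 7
Reactants: 12 3-(benzyloxy)-2-[3-(benzyloxy)-4-(methoxymethoxy)phenyl]-5,7-bis(methoxymethoxy)-4H-chromen-4-one
Product: 13 3-(benzyloxy)-2-[3-(benzyloxy)-4-hydroxyphenyl]-5,7-dihydroxy-4H-chromen-4-one (3,3'-di-O-benzylquercetin)
Conditions: conc. HCl (cat.), MeOH/THF, 50 °C
Reagents that add atoms: none
Why: Acid-catalysed transacetalisation (MOM cleavage) should free O5, O7 and O4' at once, while both benzyl ethers and the flavone core are inert to dilute methanolic acid.

Step 8
Reactants: 13 3,3'-di-O-benzylquercetin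
Product: 14 bis(triethylammonium) 3,3'-di-O-benzylquercetin 7,4'-disulfate
Conditions: SO3·NMe3 (3 equiv), Et3N (6 equiv), MeCN, 50 °C; Sephadex LH-20
Reagents that add atoms: sulfur trioxide–trimethylamine complex, C[N+](C)(C)S(=O)(=O)[O-]; triethylamine, CCN(CC)CC (counter-ions)
Why: In this O-sulfonation of phenoxides with an amine–SO3 complex the acidic 7-OH and 4'-OH react, whereas the 5-OH, locked in a six-membered hydrogen bond to the C4 carbonyl, is the least reactive flavonoid hydroxyl and should stay free with a small reagent excess.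

Step 9
Reactants: 14 bis(triethylammonium) 3,3'-di-O-benzylquercetin 7,4'-disulfate
Product: 16 3',5-dihydroxy-4',7-bis(sulfooxy)flavonol (quercetin 7,4'-bis(hydrogen sulfate)), via debenzylated triethylammonium salt 15 (not isolated)
Conditions: H2 (1 atm), 10% Pd/C, MeOH, rt; filter; Dowex 50WX8 (H+ form), H2O, 0–5 °C; freeze-dry at once
Reagents that add atoms: none
Why: Catalytic hydrogenolysis cleaves both benzyl C–O bonds under neutral conditions that leave aryl sulfate salts and the tetrasubstituted C2=C3 bond untouched, and cold cation exchange then swaps Et3NH+ for H+ to give the acid form drawn.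

Compound list
1 | 4,6-dihydroxybenzofuran-3(2H)-one | O=C1COc2cc(O)cc(O)c12 | starting material
2 | 4,6-bis(methoxymethoxy)benzofuran-3(2H)-one | O=C1COc2cc(OCOC)cc(OCOC)c12 | intermediate
3 | 2-(benzyloxy)phenol | Oc1ccccc1OCc1ccccc1 | starting material
4 | 2-(benzyloxy)-4-bromophenol | Oc1ccc(Br)cc1OCc1ccccc1 | intermediate
5 | 2-(benzyloxy)-4-bromo-1-(methoxymethoxy)benzene | COCOc1ccc(Br)cc1OCc1ccccc1 | intermediate
6 | sodium 2-[3-(benzyloxy)-4-(methoxymethoxy)phenyl]-4,6-bis(methoxymethoxy)benzofuran-3-olate (not isolated) | [Na+].[O-]c1c(-c2ccc(OCOC)c(OCc3ccccc3)c2)oc2cc(OCOC)cc(OCOC)c12 | intermediate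
7 | {2-[3-(benzyloxy)-4-(methoxymethoxy)phenyl]-4,6-bis(methoxymethoxy)benzofuran-3-yloxy}(tert-butyl)dimethylsilane | CC(C)(C)[Si](C)(C)Oc1c(-c2ccc(OCOC)c(OCc3ccccc3)c2)oc2cc(OCOC)cc(OCOC)c12 | intermediate
8 | bromoform | BrC(Br)Br | starting material
9 | (±)-1,1-dibromo-1a-[3-(benzyloxy)-4-(methoxymethoxy)phenyl]-6b-(tert-butyldimethylsiloxy)-4,6-bis(methoxymethoxy)-1a,6b-dihydro-1H-cyclopropa[b]benzofuran, ring fusion necessarily cis (not isolated) | BrC1(Br)C2(O[Si](C)(C)C(C)(C)C)c3c(OCOC)cc(OCOC)cc3OC12c1ccc(OCOC)c(OCc2ccccc2)c1 | intermediate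
10 | 2-[3-(benzyloxy)-4-(methoxymethoxy)phenyl]-3-bromo-4-(tert-butyldimethylsiloxy)-5,7-bis(methoxymethoxy)chromenylium bromide (not isolated) | [Br-].CC(C)(C)[Si](C)(C)Oc1c(Br)c(-c2ccc(OCOC)c(OCc3ccccc3)c2)[o+]c2cc(OCOC)cc(OCOC)c12 | intermediate
11 | 2-[3-(benzyloxy)-4-(methoxymethoxy)phenyl]-3-bromo-5,7-bis(methoxymethoxy)-4H-chromen-4-one | O=c1c(Br)c(-c2ccc(OCOC)c(OCc3ccccc3)c2)oc2cc(OCOC)cc(OCOC)c12 | intermediate
12 | 3-(benzyloxy)-2-[3-(benzyloxy)-4-(methoxymethoxy)phenyl]-5,7-bis(methoxymethoxy)-4H-chromen-4-one | O=c1c(OCc2ccccc2)c(-c2ccc(OCOC)c(OCc3ccccc3)c2)oc2cc(OCOC)cc(OCOC)c12 | intermediate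
13 | 3-(benzyloxy)-2-[3-(benzyloxy)-4-hydroxyphenyl]-5,7-dihydroxy-4H-chromen-4-one | O=c1c(OCc2ccccc2)c(-c2ccc(O)c(OCc3ccccc3)c2)oc2cc(O)cc(O)c12 | intermediate
14 | bis(triethylammonium) 3,3'-di-O-benzylquercetin 7,4'-disulfate | CC[NH+](CC)CC.CC[NH+](CC)CC.O=c1c(OCc2ccccc2)c(-c2ccc(OS(=O)(=O)[O-])c(OCc3ccccc3)c2)oc2cc(OS(=O)(=O)[O-])cc(O)c12 | intermediate
15 | bis(triethylammonium) quercetin 7,4'-disulfate (not isolated) | CC[NH+](CC)CC.CC[NH+](CC)CC.O=c1c(O)c(-c2ccc(OS(=O)(=O)[O-])c(O)c2)oc2cc(OS(=O)(=O)[O-])cc(O)c12 | intermediate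
16 | 3',5-dihydroxy-4',7-bis(sulfooxy)flavonol (achiral) | O=c1c(O)c(-c2ccc(OS(=O)(=O)O)c(O)c2)oc2cc(OS(=O)(=O)O)cc(O)c12 | target

Total step count: 9.
Longest linear sequence: 8 steps (3 → 4 → 5 → 7 → 11 → 12 → 13 → 14 → 16). The branch from 1 joins at step 4.

Steps most likely to fail

**Step 5 (Proposed new method).**
- What may go wrong: carbene capture at the crowded tetrasubstituted double bond may be too slow. Early loss of the silyl group may be followed by opening of an external cyclopropane bond. The carbene may insert into acetal or benzylic C–H bonds, or alkoxide may attack the freshly formed pyranone.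
- Fallback (known chemistry): it sets out from 5 and rejoins at 11, building the pyranone by chalcone cyclisation and placing bromine on C3 afterwards. Bromine–lithium exchange on 5 (n-BuLi, THF, −78 °C) gives [3-(benzyloxy)-4-(methoxymethoxy)phenyl]lithium F1, which DMF formylates, after a water quench, to 3-(benzyloxy)-4-(methoxymethoxy)benzaldehyde F2. Claisen–Schmidt condensation with commercial 2'-hydroxy-4',6'-bis(methoxymethoxy)acetophenone (KOH, EtOH, rt) gives the (E)-chalcone F3. Iodine in hot pyridine then effects oxa-Michael closure and dehydrogenation to the 3-unsubstituted flavone F4, in a basic medium that spares the acetals. C3-lithiation with LDA (THF, −78 °C), an established reaction of flavones, gives the 3-lithioflavone F5, which 1,2-dibromotetrachloroethane brominates to 11.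

**Step 4.**
- What may go wrong: the catalytic cycle may stall because the strongly stabilised enolate and the electron-rich aryl group reductively eliminate slowly. The enolate may be oxidised by air at C2, or a second arylation may creep in.
- Fallback: it sets out from 2 (with 5 as partner) and rejoins at 7, with the polarity at C2 changed from enolate arylation to cross-coupling of a metalated benzofuran. Soft enolisation of 2 (TBSOTf, Et3N, CH2Cl2, 0 °C) gives 3-(tert-butyldimethylsiloxy)-4,6-bis(methoxymethoxy)benzofuran F6. n-BuLi (THF, −78 °C) removes the acidic furan C2–H to give the 2-lithiobenzofuran F7. ZnCl2 converts F7 at once, before any O-to-C silyl shift, into the 2-benzofurylzinc chloride F8. Negishi coupling of F8 with 5 (Pd2(dba)3/SPhos, THF, 50 °C) forms the C2–aryl bond without base and delivers 7.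

**Step 6.**
- What may go wrong: β-hydride elimination from the palladium benzyloxide may lead to hydrodebromination, or benzyloxide may add to C2 and open the pyranone.
- Fallback: it sets out from 11 and rejoins at 12, installing oxygen through boron without palladium. Bromine–magnesium exchange (iPrMgCl·LiCl, THF, −40 °C) gives the 3-magnesioflavone F9, and B(OMe)3 converts it into the dimethyl flavon-3-ylboronate F10. H2O2/AcOH oxidises F10 in the same flask to the 3-hydroxyflavone F11; the metalloflavone, borate, flavonol sequence is established for flavones. BnBr/K2CO3 in DMF then benzylates O3 to give 12.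

Further compounds
F1 | step 5 | [3-(benzyloxy)-4-(methoxymethoxy)phenyl]lithium | [Li]c1ccc(OCOC)c(OCc2ccccc2)c1
F2 | step 5 | 3-(benzyloxy)-4-(methoxymethoxy)benzaldehyde | O=Cc1ccc(OCOC)c(OCc2ccccc2)c1
F3 | step 5 | (E)-3-[3-(benzyloxy)-4-(methoxymethoxy)phenyl]-1-[2-hydroxy-4,6-bis(methoxymethoxy)phenyl]prop-2-en-1-one | O=C(/C=C/c1ccc(OCOC)c(OCc2ccccc2)c1)c1c(O)cc(OCOC)cc1OCOC
F4 | step 5 | 2-[3-(benzyloxy)-4-(methoxymethoxy)phenyl]-5,7-bis(methoxymethoxy)-4H-chromen-4-one | O=c1cc(-c2ccc(OCOC)c(OCc3ccccc3)c2)oc2cc(OCOC)cc(OCOC)c12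
F5 | step 5 | {2-[3-(benzyloxy)-4-(methoxymethoxy)phenyl]-5,7-bis(methoxymethoxy)-4-oxo-4H-chromen-3-yl}lithium | O=c1c([Li])c(-c2ccc(OCOC)c(OCc3ccccc3)c2)oc2cc(OCOC)cc(OCOC)c12
F6 | step 4 | 3-(tert-butyldimethylsiloxy)-4,6-bis(methoxymethoxy)benzofuran | CC(C)(C)[Si](C)(C)Oc1coc2cc(OCOC)cc(OCOC)c12
F7 | step 4 | [3-(tert-butyldimethylsiloxy)-4,6-bis(methoxymethoxy)benzofuran-2-yl]lithium | CC(C)(C)[Si](C)(C)Oc1c([Li])oc2cc(OCOC)cc(OCOC)c12
F8 | step 4 | [3-(tert-butyldimethylsiloxy)-4,6-bis(methoxymethoxy)benzofuran-2-yl]zinc chloride | CC(C)(C)[Si](C)(C)Oc1c([Zn]Cl)oc2cc(OCOC)cc(OCOC)c12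
F9 | step 6 | {2-[3-(benzyloxy)-4-(methoxymethoxy)phenyl]-5,7-bis(methoxymethoxy)-4-oxo-4H-chromen-3-yl}magnesium chloride | O=c1c([Mg]Cl)c(-c2ccc(OCOC)c(OCc3ccccc3)c2)oc2cc(OCOC)cc(OCOC)c12
F10 | step 6 | dimethyl {2-[3-(benzyloxy)-4-(methoxymethoxy)phenyl]-5,7-bis(methoxymethoxy)-4-oxo-4H-chromen-3-yl}boronate | O=c1c(B(OC)OC)c(-c2ccc(OCOC)c(OCc3ccccc3)c2)oc2cc(OCOC)cc(OCOC)c12
F11 | step 6 | 2-[3-(benzyloxy)-4-(methoxymethoxy)phenyl]-3-hydroxy-5,7-bis(methoxymethoxy)-4H-chromen-4-one | O=c1c(O)c(-c2ccc(OCOC)c(OCc3ccccc3)c2)oc2cc(OCOC)cc(OCOC)c12
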